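Count amounts as shares of the charge. Flasks of first-order steps that differ in charge alone have turned over the same share of their charge at a given time.

| setting | Tuesday's | alder | birch | larch |
|---|---|---|---|---|
| starting material | 0.66 M | 0.60 M | 1.2 M | 2.5 M |
| remark | run made earlier |  |  |  |
| time |  | 6.0 h | 6.0 h | 6.0 h |

- Tuesday's (time / h: target / %): 0.333: 3.8; 0.833: 7.8; 1.50: 10.6; 2.50: 14.1; 4.00: 18.0

(readings scatter by 0.5 percentage points)

- what was read earlier has a scatter of 0.5 percentage points, one standard deviation
- a reading or a percentage of target counts all its forms, free or not
- "hardly changes" means that all values lie within two and a half points (for a concentration: within two and a half percent of the largest)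

- amount of target at the end, in percent of the starting material charged for alder, birch, larch, in this order
- the course of these numbers from the first flask to the last (falls all the way / hardly changes / rises all the way / rises, then falls / falls, then rises)

Read Tuesday's run late, where its curve has flattened: between 2.50 h and 4.00 h target goes from 14.1 % to 18.0 %. That gives the late turnover, the net share of the charge that target gains per hour, 0.0260 /h. It is a reading, and each of its two points carries a scatter of 0.5 percentage points.

Alder is the neighbour of Tuesday's run, with a charge of 0.60 M against 0.66 M, which is less by a factor of 0.909. If the steps are first order, that difference does not matter, and alder follows Tuesday's line in percent. Start from Tuesday's last reading and add the late turnover for the 2.00 h up to 6.0 h, which gives 23.2 %. One charge cannot prove first order, but this is my reckoning: the same share for alder, birch and larch.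

The forecast differs. It gives 25 %, 14 % and 7.5 %, a row that falls all the way, reasoning that, in the case it assumes, “the absolute amount formed barely depends on the charge”.

The flasks give 22.5 %, 22.5 % and 24.1 %, so the row hardly changes.

    crystals ⇌ target, rate k1*(cs1 - [target]) while solid is left; crystals form when [target] > cs1 (solubility = 0.430 M, k = 0.00510 /s)
    starting material ⇌ target (K = 2.30, k = 3.20 × 10⁻⁵ /s)
    starting material ⇌ isomer of the product A (K = 0.800, k = 8.40 × 10⁻⁵ /s)
    target ⇌ isomer of the product B (K = 0.500, k = 9.20 × 10⁻⁵ /s)

At 6.0 h starting material stands at 36.2 % in alder, 36.2 % in birch and 35.9 % in larch. The reckoned end lies 0.74 points above alder's value. Now apply the late turnover to larch: from 15.8 % at 3.00 h it reaches 23.6 % at 6.00 h, where larch holds 24.1 % of target, crystals of 6.71 % counted in.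

The data were computed on assumed constants, noise included.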